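The runs are simulated with constants of no real substance; scatter was added.

The ratio of catalyst charges between zeta and gamma is 4.00, yet target reads 37% and 38% at 0.500 min, so treat the rise as needing no catalyst.

| flask | starting material | catalyst | added ligand | remark | time |
|---|---|---|---|---|---|
| gamma | 0.57 M | 7.5 mM | 88 mM | run made earlier |  |
| zeta | 0.57 M | 30 mM | 88 mM | run made earlier |  |
| flask | 0.57 M | 15 mM | 88 mM |  | 40 min |

| run | time / min | target / % |
|---|---|---|
| gamma | 0.500 | 38 |
| gamma | 1.00 | 54 |
| gamma | 2.00 | 61 |
| gamma | 4.00 | 61 |
| gamma | 6.00 | 59 |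
| gamma | 12.0 | 55 |
| gamma | 25.0 | 53 |
| zeta | 0.500 | 37 |
| zeta | 1.00 | 51 |
| zeta | 2.00 | 50 |
| zeta | 4.00 | 54 |
| zeta | 6.00 | 51 |
| zeta | 12.0 | 50 |
| zeta | 25.0 | 53 |

(each reading ± 1.5 percentage points)

- time up to 40 min at which target stands highest
- the amount of target, in percent of the starting material charged, at that time

- the numbers in the tables scatter with a standard deviation of 1.5 percentage points
- steps thought possible: isomer of the product + catalyst <-> starting material + catalyst; catalyst + added ligand <-> idle complex; target + catalyst <-> isomer of the product + catalyst; starting material <-> target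

From gamma's first two readings, get the rise rate f = 1.73 min⁻¹ toward a plateau P = 65.6%. Take zeta's last reading, F = 53.0%, as the final level. Freeze the free share of catalyst, because added ligand at 88 mM exceeds the largest catalyst charge, 30 mM. The excess of target over F then falls in a pseudo-first-order way. Read gamma between 4.00 min and 12.0 min to get g = 23.1 L mol⁻¹ min⁻¹, the drain constant, the decay rate of that excess per catalyst charged.

For the flask, the drain rate is d = 0.347 min⁻¹, so target at time t is T = F + (P−F)exp(−dt) − P exp(−ft). By my reckoning, it peaks at 2.35 min with 57.5%. Take the target then, and add no catalyst: at 4.00 min zeta read 54%, below gamma's 61%.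

The forecast gives 58% at 2.3 min, holding that “formation is uncatalysed”. The flask gives 59.3% at 2.08 min.

    isomer of the product + catalyst ⇌ starting material + catalyst, rate k1*[catalyst]*[isomer of the product] forward; the back reaction follows from the equilibrium constant (k = 19.0 L mol⁻¹ min⁻¹)
    catalyst + added ligand ⇌ idle complex, settled at all times (K = 35.0 L mol⁻¹)
    target + catalyst ⇌ isomer of the product + catalyst, rate k3*[catalyst]*[target] forward; the back reaction follows from the equilibrium constant (K = 0.490, k = 20.0 L mol⁻¹ min⁻¹)
    starting material ⇌ target (K = 2.30, k = 1.20 min⁻¹)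

At 4.00 min, g gives this flask 56.1% target, and it holds 56.7%. Now carry g to the neighbouring flask with 0.0037 M of catalyst: its drain rate is 0.0855 min⁻¹, so the reckoned peak comes at 2.83 min with 62.4%, against a simulated best of 65.8%. The reckoned target at 40.0 min is 53.4%, and that neighbouring flask holds 52.9%.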